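**Plan**
1. Retrosynthesis cuts the C3–C(=O)Ar bond (aroylation of a lactone enolate), then the lactone O1–C2 bond and the C4–C5 bond of (R)-4-veratryl-γ-butyrolactone, after an oxygen is put back on the benzylic carbon C7′.
2. Enabling feature: C4 of the lactone ring carries the CH2O carbon C5 and is bonded to C7′. A hydroxyl placed temporarily on C7′ holds a BrCH2SiMe2 tether whose CH2 (the future C5) is delivered to C4 through a 1,2-oxasilolane ring.
3. Forward: veratraldehyde plus vinyl Grignard, lipase resolution, cross-metathesis with methyl acrylate (chain C7′–C4–C3–C2), silylation, 5-exo radical closure (temporary oxasilolane ring), Tamao oxidation, hydrogenolysis with lactone ring closure, C3 aroylation, debenzylation.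
4. Stereochemistry: the C7′ carbinol centre comes from the enzymatic resolution, is relayed to C4 by the trans-selective cyclisation and is then erased. C3 settles trans to C4 through enolate face selection and thermodynamic control.

Key step: step 5

Remark: C3 of the target lies between two carbonyl groups and is expected to rest in the trans (3S,4R) arrangement, which is the isomer drawn. The methyl ester is used as spectator ester so that methanol in the Tamao step cannot scramble it. 4-(Benzyloxy)-3-methoxybenzoic acid is taken as a purchased material.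

**Step 1**
Reactants: 1 veratraldehyde; 2 vinylmagnesium bromide
Product: 4 rac-1-(3,4-dimethoxyphenyl)prop-2-en-1-yl acetate, via bromomagnesium alkoxide 3 (not isolated)
Conditions: CH2=CHMgBr (1.2 equiv), THF, 0 °C; then Ac2O (1.5 equiv), 0 °C to rt
Reagents that add atoms: acetic anhydride, CC(=O)OC(C)=O
Why: Grignard 1,2-addition to the aldehyde followed by acetylation of the magnesium alkoxide in the same flask; the carbinol centre forms racemic and is resolved in step 2.

**Step 2**
Reactants: 4 rac-1-(3,4-dimethoxyphenyl)prop-2-en-1-yl acetate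
Product: 5 (R)-1-(3,4-dimethoxyphenyl)prop-2-en-1-ol
Conditions: Novozym 435 (immobilised Candida antarctica lipase B), 1-butanol (3 equiv), MTBE, 30 °C, stopped short of half conversion
Reagents that add atoms: none
Why: Lipase-catalysed kinetic resolution by transesterification, in which the enzyme should cleave the acetate enantiomer that places the aryl group in its large pocket and the vinyl group in the medium one, that is the (R)-ester, so that (R)-5 is released and the unreacted (S)-acetate is separated (at most half of 4 is used).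

**Step 3**
Reactants: 5 (R)-1-(3,4-dimethoxyphenyl)prop-2-en-1-ol; 6 methyl acrylate
Product: 7 methyl (R,E)-4-(3,4-dimethoxyphenyl)-4-hydroxybut-2-enoate
Conditions: methyl acrylate (4 equiv), second-generation Grubbs catalyst RuCl2(=CHPh)(PCy3)(H2IMes) (3 mol%), CH2Cl2, 40 °C
Reagents that add atoms: none
Why: Olefin cross-metathesis of a terminal allylic alcohol with an acrylate, which is E-selective and does not touch the carbinol centre.

**Step 4**
Reactants: 7 methyl (R,E)-4-(3,4-dimethoxyphenyl)-4-hydroxybut-2-enoate; 8 (bromomethyl)chlorodimethylsilane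
Product: 9 methyl (R,E)-4-{[(bromomethyl)dimethylsilyl]oxy}-4-(3,4-dimethoxyphenyl)but-2-enoate
Conditions: BrCH2SiMe2Cl (1.2 equiv), Et3N, DMAP (cat.), CH2Cl2, 0 °C; filtered and used without silica chromatography
Reagents that add atoms: none
Why: O-silylation of a secondary alcohol with a chlorosilane and an amine base, with no change at the carbinol carbon.

**Step 5**
Reactants: 9 methyl (R,E)-4-{[(bromomethyl)dimethylsilyl]oxy}-4-(3,4-dimethoxyphenyl)but-2-enoate
Product: 10 methyl 2-[(4S,5R)-5-(3,4-dimethoxyphenyl)-2,2-dimethyl-1,2-oxasilolan-4-yl]acetate (trans)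
Conditions: Bu3SnH (1.3 equiv, syringe pump), AIBN (0.1 equiv), benzene (0.02 M), 80 °C
Reagents that add atoms: none
Why: The tributyltin radical abstracts bromine from 9, the α-silyl carbon radical adds intramolecularly to the β-carbon of the enoate, and the adduct radical α to the ester takes hydrogen from Bu3SnH; this is the known silicon-tethered radical cyclisation of (bromomethyl)dimethylsilyl ethers of allylic alcohols. The 1,2-oxasilolane ring closes in the 5-exo-trig mode and forms the bond that becomes C4–C5 of the lactone. The new stereocentre (C4 of the oxasilolane) is controlled by the carbinol centre C5: in the chair-like transition state the aryl group sits pseudo-equatorial and the enoate arm avoids it, so the trans (4S,5R) ring should predominate. The step needs 5-exo over 6-endo closure and cyclisation ahead of direct C–Br reduction; the ester at the alkene terminus secures the first by polarity matching and by stabilising the adduct radical, and slow addition of the stannane at high dilution secures the second. Any cis isomer would lead to the enantiomeric lactone once the carbinol centre is removed, so it is separated by chromatography here or at the diol stage.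

**Step 6**
Reactants: 10 methyl 2-[(4S,5R)-5-(3,4-dimethoxyphenyl)-2,2-dimethyl-1,2-oxasilolan-4-yl]acetate
Product: 11 methyl (3R,4R)-4-(3,4-dimethoxyphenyl)-4-hydroxy-3-(hydroxymethyl)butanoate
Conditions: 30% H2O2, KF, KHCO3, THF/MeOH (1:1), rt
Reagents that add atoms: hydrogen peroxide, OO
Why: Tamao oxidation of the alkoxysilane C–Si bond turns the ring CH2–Si into the CH2OH of the future C5 and frees the benzylic hydroxyl; any lactone formed by loss of methanol converges in step 7.

**Step 7**
Reactants: 11 methyl (3R,4R)-4-(3,4-dimethoxyphenyl)-4-hydroxy-3-(hydroxymethyl)butanoate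
Product: 13 (R)-4-(3,4-dimethoxybenzyl)dihydrofuran-2(3H)-one, via methyl (R)-4-(3,4-dimethoxyphenyl)-3-(hydroxymethyl)butanoate 12 (not isolated)
Conditions: H2 (1 atm), 10% Pd/C, AcOH, HClO4 (cat.), rt
Reagents that add atoms: none
Why: Acid-assisted catalytic hydrogenolysis of the electron-rich benzylic C–O bond and acid-catalysed lactonisation (in either order), as is usual for benzylic hydroxyl groups of veratryl-type lignan lactones; the neighbouring stereocentre is not involved and becomes C4 (R) of the lactone.

**Step 8**
Reactants: 14 4-(benzyloxy)-3-methoxybenzoic acid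
Product: 15 4-(benzyloxy)-3-methoxybenzoyl chloride
Conditions: (COCl)2 (1.3 equiv), DMF (cat.), CH2Cl2, 0 °C to rt; evaporated and used crude
Reagents that add atoms: oxalyl chloride, O=C(Cl)C(=O)Cl
Why: Standard acid chloride formation through the chloroiminium (Vilsmeier-type) activation of the carboxylic acid.

**Step 9**
Reactants: 13 (R)-4-(3,4-dimethoxybenzyl)dihydrofuran-2(3H)-one; 15 4-(benzyloxy)-3-methoxybenzoyl chloride
Product: 18 (3S,4R)-3-[4-(benzyloxy)-3-methoxybenzoyl]-4-(3,4-dimethoxybenzyl)dihydrofuran-2(3H)-one, via lactone lithium enolate 16 (not isolated), via keto lactone lithium enolate 17 (not isolated)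
Conditions: LiN(SiMe3)2 (2.2 equiv), THF, −78 °C; then 15 (1.05 equiv), −78 to −40 °C; aq NH4Cl
Reagents that add atoms: none
Why: Claisen-type C-acylation of the lactone lithium enolate by the aroyl chloride, in which attack anti to the C4 benzyl group and reprotonation of the doubly stabilised product enolate on work-up both favour the trans (3S) isomer.

**Step 10**
Reactants: 18 (3S,4R)-3-[4-(benzyloxy)-3-methoxybenzoyl]-4-(3,4-dimethoxybenzyl)dihydrofuran-2(3H)-one
Product: 19 (3S,4R)-4-(3,4-dimethoxybenzyl)-3-(4-hydroxy-3-methoxybenzoyl)dihydrofuran-2(3H)-one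
Conditions: H2 (1 atm), 10% Pd/C, EtOAc, rt, stopped when 18 is consumed
Reagents that add atoms: none
Why: Hydrogenolysis of the benzyl aryl ether under neutral conditions, which should leave the aryl ketone and the lactone intact while C3 stays in the thermodynamically preferred trans configuration.

**Compound list**
1 | veratraldehyde (3,4-dimethoxybenzaldehyde) | COc1ccc(C=O)cc1OC | starting material
2 | vinylmagnesium bromide | C=C[Mg]Br | starting material
3 | bromomagnesium 1-(3,4-dimethoxyphenyl)prop-2-en-1-olate (racemic) | C=CC(O[Mg]Br)c1ccc(OC)c(OC)c1 | intermediate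
4 | rac-1-(3,4-dimethoxyphenyl)prop-2-en-1-yl acetate | C=CC(OC(C)=O)c1ccc(OC)c(OC)c1 | intermediate
5 | (R)-1-(3,4-dimethoxyphenyl)prop-2-en-1-ol | C=C[C@@H](O)c1ccc(OC)c(OC)c1 | intermediate
6 | methyl acrylate | C=CC(=O)OC | starting material
7 | methyl (R,E)-4-(3,4-dimethoxyphenyl)-4-hydroxybut-2-enoate | COC(=O)/C=C/[C@@H](O)c1ccc(OC)c(OC)c1 | intermediate
8 | (bromomethyl)chlorodimethylsilane | C[Si](C)(Cl)CBr | starting material
9 | methyl (R,E)-4-{[(bromomethyl)dimethylsilyl]oxy}-4-(3,4-dimethoxyphenyl)but-2-enoate | COC(=O)/C=C/[C@@H](O[Si](C)(C)CBr)c1ccc(OC)c(OC)c1 | intermediate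
10 | methyl 2-[(4S,5R)-5-(3,4-dimethoxyphenyl)-2,2-dimethyl-1,2-oxasilolan-4-yl]acetate | C[Si]1(C)C[C@@H](CC(=O)OC)[C@H](c2ccc(OC)c(OC)c2)O1 | intermediate
11 | methyl (3R,4R)-4-(3,4-dimethoxyphenyl)-4-hydroxy-3-(hydroxymethyl)butanoate | OC[C@@H](CC(=O)OC)[C@@H](O)c1ccc(OC)c(OC)c1 | intermediate
12 | methyl (R)-4-(3,4-dimethoxyphenyl)-3-(hydroxymethyl)butanoate | OC[C@@H](CC(=O)OC)Cc1ccc(OC)c(OC)c1 | intermediate
13 | (R)-4-(3,4-dimethoxybenzyl)dihydrofuran-2(3H)-one | O=C1C[C@@H](Cc2ccc(OC)c(OC)c2)CO1 | intermediate
14 | 4-(benzyloxy)-3-methoxybenzoic acid | COc1cc(C(=O)O)ccc1OCc1ccccc1 | starting material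
15 | 4-(benzyloxy)-3-methoxybenzoyl chloride | COc1cc(C(Cl)=O)ccc1OCc1ccccc1 | intermediate
16 | lithium enolate of lactone 13 | [Li]OC1=C[C@@H](Cc2ccc(OC)c(OC)c2)CO1 | intermediate
17 | lithium enolate of keto lactone 18 | COc1cc(C(O[Li])=C2C(=O)OC[C@@H]2Cc2ccc(OC)c(OC)c2)ccc1OCc1ccccc1 | intermediate
18 | (3S,4R)-3-[4-(benzyloxy)-3-methoxybenzoyl]-4-(3,4-dimethoxybenzyl)dihydrofuran-2(3H)-one | COc1cc(C(=O)[C@H]2C(=O)OC[C@@H]2Cc2ccc(OC)c(OC)c2)ccc1OCc1ccccc1 | intermediate
19 | (3S,4R)-4-(3,4-dimethoxybenzyl)-3-(4-hydroxy-3-methoxybenzoyl)dihydrofuran-2(3H)-one | COc1cc(C(=O)[C@H]2C(=O)OC[C@@H]2Cc2ccc(OC)c(OC)c2)ccc1O | target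

**Step count**
Total: 10 steps. Longest linear sequence: 9 steps (steps 1–7, 9 and 10); step 8 is a one-step side branch.

**Steps most likely to fail**

Step 5. The tin hydride may reduce the C–Br bond before the ring closes, or the transition state may discriminate too weakly between trans and cis, which would erode the enantiomeric purity of 13 once the carbinol centre is removed. The fallback sets out from veratraldehyde 1 and comes back at lactone 13. Stobbe condensation of 1 with dimethyl succinate (NaOMe, MeOH, reflux) would give (E)-4-(3,4-dimethoxyphenyl)-3-(methoxycarbonyl)but-3-enoic acid F1. Asymmetric hydrogenation with [Rh(cod)((S,S)-Et-DuPhos)]BF4 (H2 5 atm, MeOH, catalytic NaOMe) should give (R)-4-(3,4-dimethoxyphenyl)-3-(methoxycarbonyl)butanoic acid F2. Chemoselective reduction of the ester in the potassium carboxylate (KOH, then Ca(BH4)2, EtOH) and acidification (HCl) would close the lactone 13.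

Step 9. The enolate may be acylated on oxygen or twice, or the acidic product may quench unreacted enolate and stall the conversion. The fallback sets out from lactone 13 and comes back at keto lactone 18. Aldol addition of the lithium enolate 16 (LiN(SiMe3)2, THF, −78 °C) to 4-(benzyloxy)-3-methoxybenzaldehyde, anti to the C4 substituent, would give (3S,4R)-3-{[4-(benzyloxy)-3-methoxyphenyl](hydroxy)methyl}-4-(3,4-dimethoxybenzyl)dihydrofuran-2(3H)-one F3 as a mixture of carbinol epimers. Oxidation of this benzylic alcohol with Dess–Martin periodinane (CH2Cl2, rt) would give 18.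

Step 7. Under the acidic conditions the benzylic alcohol may dehydrate towards the styrene, whose hydrogenation would scramble the adjacent stereocentre, or C–O cleavage may stall. The fallback sets out from diol ester 11 and comes back at lactone 13. Acetylation (Ac2O, pyridine, DMAP) would give methyl (3R,4R)-4-acetoxy-3-(acetoxymethyl)-4-(3,4-dimethoxyphenyl)butanoate F4. Its benzylic acetate should be cleaved by hydrogenolysis without added acid (H2, 10% Pd/C, EtOAc) to give methyl (R)-4-acetoxy-3-(3,4-dimethoxybenzyl)butanoate F5. Methanolysis of the acetate (K2CO3, MeOH) to hydroxy ester 12 and brief treatment with TsOH (cat.) would close 13.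

**Further compounds**
F1 | step 5 | (E)-4-(3,4-dimethoxyphenyl)-3-(methoxycarbonyl)but-3-enoic acid | COC(=O)/C(CC(=O)O)=C/c1ccc(OC)c(OC)c1
F2 | step 5 | (R)-4-(3,4-dimethoxyphenyl)-3-(methoxycarbonyl)butanoic acid | COC(=O)[C@@H](CC(=O)O)Cc1ccc(OC)c(OC)c1
F3 | step 9 | (3S,4R)-3-{[4-(benzyloxy)-3-methoxyphenyl](hydroxy)methyl}-4-(3,4-dimethoxybenzyl)dihydrofuran-2(3H)-one (carbinol epimers) | COc1cc(C(O)[C@H]2C(=O)OC[C@@H]2Cc2ccc(OC)c(OC)c2)ccc1OCc1ccccc1
F4 | step 7 | methyl (3R,4R)-4-acetoxy-3-(acetoxymethyl)-4-(3,4-dimethoxyphenyl)butanoate | CC(=O)OC[C@@H](CC(=O)OC)[C@@H](OC(C)=O)c1ccc(OC)c(OC)c1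
F5 | step 7 | methyl (R)-4-acetoxy-3-(3,4-dimethoxybenzyl)butanoate | CC(=O)OC[C@@H](CC(=O)OC)Cc1ccc(OC)c(OC)c1
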